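**Retrosynthetic overview**
1. Target ⇒ C6-allyl oxocane. The E-enyne is grown last from the allyl group by cross-metathesis to the enal and a one-carbon Colvin homologation.
2. Oxocane ⇒ all-cis 2-allyl-3-chloro-oxolane (ring A) carrying a (1S,3E)-1-acetoxyhex-3-enyl arm. A bromonium-induced five-to-eight ring expansion runs through a 1-oxoniabicyclo[3.3.0]octane, is relayed by the acetate and ended by chloride. It makes O–C12, C13–Br and C9–Cl.
3. Arm ⇒ ring A epoxide + (E)-but-1-enyl Grignard reagent (from but-1-yne), with the alkoxide trapped as the acetate.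
4. Ring A ⇒ 5-endo chloroetherification of a Z-homoallylic alcohol ⇐ Lindlar reduction ⇐ mono-alkynylation of (S,S)-diepoxybutane with pent-1-en-4-yne. C9 and C10 come from the chiral pool.
5. Ring order: ring A (oxolane) → transient ring B (bicyclic oxonium) → oxocane.

Numbering used in the comments: natural-product numbering, C1 = alkyne CH, ring oxygen between C6 and C12, C15 = CH3.
Assumption: (S,S)-diepoxybutane (made from L-tartaric acid), pent-1-en-4-yne, but-1-yne and crotonaldehyde are taken as catalogue chemicals.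

**Step 1**
Reactants: 1 (2S,3S)-2,2'-bioxirane ((S,S)-1,2:3,4-diepoxybutane); 2 pent-1-en-4-yne
Product: 4 (1S)-1-[(2S)-oxiran-2-yl]hept-6-en-3-yn-1-ol, via lithium pent-4-en-1-yn-1-ide 3 (not isolated)
Conditions: 2, n-BuLi, THF, −78 °C; BF3·OEt2, then 1 (2.5 equiv), −78 °C
Reagents that add atoms: none
Why: Yamaguchi–Hirao alkynylation: the BF3-activated terminal epoxide is opened at its CH2 end by the lithium acetylide, the excess of the C2-symmetric diepoxide (homotopic ends) suppresses double opening, and C9 and C10 are carried over unchanged from 1.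

**Step 2**
Reactants: 4 (1S)-1-[(2S)-oxiran-2-yl]hept-6-en-3-yn-1-ol
Product: 5 (1S,3Z)-1-[(2S)-oxiran-2-yl]hepta-3,6-dien-1-ol
Conditions: H2 (1 atm, stopped at 1.0 equiv), Lindlar catalyst (Pd/CaCO3, Pb(OAc)2), quinoline, EtOAc, 0 °C
Reagents that add atoms: none
Why: Lindlar semihydrogenation: syn delivery of H2 to the alkyne gives the Z-alkene, and the poisoned catalyst with controlled uptake leaves the terminal alkene and the epoxide alone.

**Step 3**
Reactants: 5 (1S,3Z)-1-[(2S)-oxiran-2-yl]hepta-3,6-dien-1-ol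
Product: 6 (2S,3S,5S)-3-chloro-5-[(2S)-oxiran-2-yl]-2-(prop-2-en-1-yl)oxolane (all-cis ring A)
Conditions: NCS (1.1 equiv), Ph3P=S (10 mol %), 4 Å MS, CH2Cl2, −20 °C to rt, dark
Reagents that add atoms: N-chlorosuccinimide, O=C1CCC(=O)N1Cl
Why: 5-endo-trig haloetherification with Lewis-base-activated NCS: anti addition of Cl and the C9 oxygen across the Z-alkene fixes C6/C7 as 2,3-cis, the envelope transition state with the oxiranyl group pseudo-equatorial places it cis to the halogen (the rule for Z-homoallylic alcohols in the iodine series), so the all-cis (6S,7S) oxolane forms while the C10 oxygen stays masked as the epoxide.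

**Step 4**
Reactants: 7 but-1-yne
Product: 9 (E)-1-iodobut-1-ene, via (E)-but-1-enylzirconocene chloride 8 (not isolated)
Conditions: Cp2Zr(H)Cl, CH2Cl2, 0 °C to rt; I2, 0 °C
Reagents that add atoms: iodine, [I][I]
Why: Hydrozirconation–iodinolysis: syn, terminal-selective Zr–H addition and retentive C–Zr to C–I exchange give only the E-iodide.

**Step 5**
Reactants: 9 (E)-1-iodobut-1-ene; 6 (2S,3S,5S)-3-chloro-5-[(2S)-oxiran-2-yl]-2-(prop-2-en-1-yl)oxolane
Product: 12 (1S,3E)-1-[(2S,4S,5S)-4-chloro-5-(prop-2-en-1-yl)oxolan-2-yl]hex-3-en-1-yl acetate, via (E)-but-1-enylmagnesium chloride 10 (not isolated), via chloromagnesium alkoxide 11 (not isolated)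
Conditions: 9, iPrMgCl·LiCl, THF, rt; CuI (10 mol %), 6, −30 to 0 °C; then Ac2O, DMAP (cat.), 0 °C to rt
Reagents that add atoms: acetic anhydride, CC(=O)OC(C)=O
Why: Iodine–magnesium exchange with retention of alkene geometry, copper-catalysed SN2 opening of the terminal epoxide at C11 and in-flask acetylation of the alkoxide; C10 is untouched, and the secondary chloride and the allyl group are inert to the organocopper species at low temperature.

**Step 6**
Reactants: 12 (1S,3E)-1-[(2S,4S,5S)-4-chloro-5-(prop-2-en-1-yl)oxolan-2-yl]hex-3-en-1-yl acetate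
Product: 15 (2R,4S,5S,7S,8S)-2-[(1S)-1-bromopropyl]-5,7-dichloro-8-(prop-2-en-1-yl)oxocan-4-yl acetate, via bicyclic oxonium salt 13 (not isolated), via acetoxonium salt 14 (not isolated)
Conditions: Et2SBr·SbCl6 (1.05 equiv), MeNO2, −25 °C, 5 min; then Et4NCl (3 equiv), CH2Cl2, −25 °C to rt
Reagents that add atoms: bromodiethylsulfonium hexachloroantimonate, CC[S+](Br)CC.Cl[Sb-](Cl)(Cl)(Cl)(Cl)Cl; tetraethylammonium chloride, CC[N+](CC)(CC)CC.[Cl-]
Why: Proposed new method: Br+ passes from the sulfonium salt to the more electron-rich E-1,2-dialkyl alkene (the monosubstituted allyl group is much slower), and the ring A oxygen attacks C12 in a 5-exo, anti fashion, which puts the CHBrEt group on the convex face of the 1-oxoniabicyclo[3.3.0]octane 13 and so sets 12R,13S and the trans relation of the two ether side chains; the C10 acetate carbonyl then attacks C9 from the rear and cleaves the central C9–O bond (first inversion, five-to-eight ring expansion), just as the Boc carbonyl does in the known BDSB ring expansion of oxolanyl tert-butyl carbonates, but because an acetate cannot shed a cation the cis-fused 1,3-dioxolan-2-ylium hexachloroantimonate 14 persists (salts of this class are isolable) until free chloride opens it by SN2 at C9 (second inversion, net retention at C9, trans chloro-acetate); C9 is expected to be preferred over C10 because the rear face of C10 is screened by the 1,3-related C12 side chain, and the all-chloride antimonate keeps bromide out of this last event; the closest known reaction types are the bromonium-induced oxolane ring expansion and the halide opening of acetoxonium ions (Mattocks–Moffatt, orthoester/TMSCl).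

**Step 7**
Reactants: 15 (2R,4S,5S,7S,8S)-2-[(1S)-1-bromopropyl]-5,7-dichloro-8-(prop-2-en-1-yl)oxocan-4-yl acetate; 16 (E)-but-2-enal (crotonaldehyde)
Product: 17 (2R,4S,5S,7S,8S)-2-[(1S)-1-bromopropyl]-5,7-dichloro-8-[(2E)-4-oxobut-2-en-1-yl]oxocan-4-yl acetate
Conditions: 16 (5 equiv), second-generation Hoveyda–Grubbs catalyst (5 mol %), CH2Cl2, 40 °C
Reagents that add atoms: none
Why: Olefin cross-metathesis of an unhindered terminal alkene with an electron-poor enal partner is E-selective under thermodynamic control, and 15 holds no other alkene.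

**Step 8**
Reactants: 17 (2R,4S,5S,7S,8S)-2-[(1S)-1-bromopropyl]-5,7-dichloro-8-[(2E)-4-oxobut-2-en-1-yl]oxocan-4-yl acetate
Product: 19 (2R,4S,5S,7S,8S)-2-[(1S)-1-bromopropyl]-5,7-dichloro-8-[(2E)-pent-2-en-4-yn-1-yl]oxocan-4-yl acetate (target), via alkylidene carbene 18 (not isolated)
Conditions: TMSCHN2, LDA, THF, −78 °C; then 17, −78 to −20 °C; aq. NH4Cl
Reagents that add atoms: (trimethylsilyl)diazomethane, C[Si](C)(C)C=[N+]=[N-]
Why: Colvin rearrangement: lithiated TMS-diazomethane adds to the aldehyde, Peterson-type loss of silanolate and then of N2 gives carbene 18, whose 1,2-hydride shift gives the terminal alkyne with the E-alkene unchanged, and at low temperature the acetate and the secondary halides are not attacked.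

**Compound list**
1 | (2S,3S)-2,2'-bioxirane | C1O[C@@H]1[C@@H]1CO1 | starting material
2 | pent-1-en-4-yne | C=CCC#C | starting material
3 | lithium pent-4-en-1-yn-1-ide | [Li]C#CCC=C | intermediate (not isolated)
4 | (1S)-1-[(2S)-oxiran-2-yl]hept-6-en-3-yn-1-ol | C=CCC#CC[C@H](O)[C@@H]1CO1 | intermediate
5 | (1S,3Z)-1-[(2S)-oxiran-2-yl]hepta-3,6-dien-1-ol | C=CC/C=C\C[C@H](O)[C@@H]1CO1 | intermediate
6 | (2S,3S,5S)-3-chloro-5-[(2S)-oxiran-2-yl]-2-(prop-2-en-1-yl)oxolane | C=CC[C@@H]1O[C@H]([C@@H]2CO2)C[C@@H]1Cl | intermediate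
7 | but-1-yne | CCC#C | starting material
8 | (E)-but-1-enylzirconocene chloride | CC/C=C/[Zr](Cl)(C1C=CC=C1)C1C=CC=C1 | intermediate (not isolated)
9 | (E)-1-iodobut-1-ene | CC/C=C/I | intermediate
10 | (E)-but-1-enylmagnesium chloride (LiCl complex) | CC/C=C/[Mg]Cl | intermediate (not isolated)
11 | chloromagnesium (1S,3E)-1-[(2S,4S,5S)-4-chloro-5-(prop-2-en-1-yl)oxolan-2-yl]hex-3-en-1-olate | C=CC[C@@H]1O[C@H]([C@@H](O[Mg]Cl)C/C=C/CC)C[C@@H]1Cl | intermediate (not isolated)
12 | (1S,3E)-1-[(2S,4S,5S)-4-chloro-5-(prop-2-en-1-yl)oxolan-2-yl]hex-3-en-1-yl acetate | C=CC[C@@H]1O[C@H]([C@@H](OC(C)=O)C/C=C/CC)C[C@@H]1Cl | intermediate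
13 | 6-acetoxy-8-[(1S)-1-bromopropyl]-3-chloro-2-(prop-2-en-1-yl)-1-oxoniabicyclo[3.3.0]octane hexachloroantimonate; O+ bonded to C6, C9, C12; 6S,7S,9S,10S,12R,13S; allyl and Cl endo, bromopropyl exo | C=CC[C@@H]1[O+]2[C@@H]([C@@H](Br)CC)C[C@H](OC(C)=O)[C@@H]2C[C@@H]1Cl.Cl[Sb-](Cl)(Cl)(Cl)(Cl)Cl | intermediate (not isolated)
14 | oxocane with a cis-fused 2-methyl-1,3-dioxolan-2-ylium ring on C9/C10, hexachloroantimonate; 6S,7S,9R,10S,12R,13S | C=CC[C@@H]1O[C@@H]([C@@H](Br)CC)C[C@@H]2OC(C)=[O+][C@@H]2C[C@@H]1Cl.Cl[Sb-](Cl)(Cl)(Cl)(Cl)Cl | intermediate (not isolated)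
15 | (2R,4S,5S,7S,8S)-2-[(1S)-1-bromopropyl]-5,7-dichloro-8-(prop-2-en-1-yl)oxocan-4-yl acetate | C=CC[C@@H]1O[C@@H]([C@@H](Br)CC)C[C@H](OC(C)=O)[C@@H](Cl)C[C@@H]1Cl | intermediate
16 | (E)-but-2-enal | C/C=C/C=O | starting material
17 | (2R,4S,5S,7S,8S)-2-[(1S)-1-bromopropyl]-5,7-dichloro-8-[(2E)-4-oxobut-2-en-1-yl]oxocan-4-yl acetate | O=C/C=C/C[C@@H]1O[C@@H]([C@@H](Br)CC)C[C@H](OC(C)=O)[C@@H](Cl)C[C@@H]1Cl | intermediate
18 | alkylidene carbene (C1 carbene carbon, C1=C2, E-C3=C4) on the same oxocane | [C]=C/C=C/C[C@@H]1O[C@@H]([C@@H](Br)CC)C[C@H](OC(C)=O)[C@@H](Cl)C[C@@H]1Cl | intermediate (not isolated)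
19 | (2R,4S,5S,7S,8S)-2-[(1S)-1-bromopropyl]-5,7-dichloro-8-[(2E)-pent-2-en-4-yn-1-yl]oxocan-4-yl acetate | C#C/C=C/C[C@@H]1O[C@@H]([C@@H](Br)CC)C[C@H](OC(C)=O)[C@@H](Cl)C[C@@H]1Cl | target

**Step count**
Total steps: 8. Longest linear sequence: 7 (steps 1, 2, 3, 5, 6, 7, 8).

**Three steps most likely to fail**

Step 6 (the proposed new step).
- The acetate may capture the bromonium ion directly in a 6-exo mode.
- The concave face of 13 is crowded by the allyl group and the chlorine.
- Chloride may open 14 at C10, or may intercept 13 (in equilibrium with 14 through transannular return of the ring oxygen) at C9, C6 or C12.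
- Liberated Et2S may compete as a nucleophile before chloride is added.
- The sulfonium hexachloroantimonate is itself new. It would be prepared beforehand like BDSB, from Et2S, BrCl and SbCl5.

The fallback uses known chemistry, sets out from 6 and comes back at 15. The alkoxide 11, made as in step 5, is quenched with Boc2O instead of Ac2O to give the tert-butyl carbonate F1. BDSB (Et2SBr·SbCl5Br, MeNO2, −25 °C), the established reagent for this substrate class, gives the ring-expanded cis-fused cyclic carbonate F2 with loss of the tert-butyl cation. K2CO3/MeOH frees the cis-diol F3. MeC(OMe)3/PPTS gives the cyclic orthoacetate F4, and TMSCl in CH2Cl2 converts it into 15 by the standard diol-to-chloroacetate protocol, with inversion at the carbon that takes up chloride.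

Step 3.
- An unactivated Z-dialkyl alkene is a slow partner for chloriranium formation.
- Allylic chlorination at the doubly allylic C5 may compete.
- The epoxide oxygen may attack C7 in a 5-exo mode.
- The 2,5-cis selectivity may be only modest.

The fallback sets out from 1 and 2 and comes back at 6. It replaces addition across an alkene by epoxide opening and hydroxyl inversion. Hydroalumination of 2 with DIBAL-H gives the (E)-dienylalane F5. n-BuLi turns it into the lithium alanate F6, which opens 1 to the E-dienol F7. Shi epoxidation (D-fructose-derived ketone, Oxone, pH 10.5) attacks only the E-disubstituted alkene and gives the (R,R)-epoxide F8 under catalyst control. CSA closes it 5-endo with inversion at C6 to the 3-hydroxyoxolane F9, whose OH is trans to both side chains and so cannot reach the terminal epoxide. Appel chlorination (PPh3, CCl4) then inverts C7 and gives 6.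

Step 8.
- The enal has acidic γ-hydrogens at C5 next to the C6 ether, so ring-opening elimination is possible.
- The silanolate formed in the reaction can cleave the acetate on warming.

The fallback sets out from 15 and comes back at 19. It replaces enal homologation by olefination of the C4 aldehyde. Ozonolysis of 15 (O3, CH2Cl2, −78 °C; Me2S) gives the aldehyde F10. Horner–Wadsworth–Emmons reaction with diethyl [3-(trimethylsilyl)prop-2-yn-1-yl]phosphonate (LiHMDS, THF, −78 °C) gives the E-silyl enyne F11. TBAF buffered with AcOH at 0 °C removes the silyl group and gives 19.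

**Further compounds**
F1 | step 6 | tert-butyl (1S,3E)-1-[(2S,4S,5S)-4-chloro-5-(prop-2-en-1-yl)oxolan-2-yl]hex-3-en-1-yl carbonate | C=CC[C@@H]1O[C@H]([C@@H](OC(=O)OC(C)(C)C)C/C=C/CC)C[C@@H]1Cl
F2 | step 6 | cis-fused C9/C10 cyclic carbonate of (2R,4S,5R,7S,8S)-2-[(1S)-1-bromopropyl]-7-chloro-8-(prop-2-en-1-yl)oxocane-4,5-diol | C=CC[C@@H]1O[C@@H]([C@@H](Br)CC)C[C@@H]2OC(=O)O[C@@H]2C[C@@H]1Cl
F3 | step 6 | (2R,4S,5R,7S,8S)-2-[(1S)-1-bromopropyl]-7-chloro-8-(prop-2-en-1-yl)oxocane-4,5-diol | C=CC[C@@H]1O[C@@H]([C@@H](Br)CC)C[C@H](O)[C@H](O)C[C@@H]1Cl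
F4 | step 6 | cyclic methyl orthoacetate of F3 (2-methoxy-2-methyl-1,3-dioxolane on C9/C10, epimers at the orthoester carbon) | C=CC[C@@H]1O[C@@H]([C@@H](Br)CC)C[C@@H]2OC(C)(OC)O[C@@H]2C[C@@H]1Cl
F5 | step 3 | diisobutyl[(E)-penta-1,4-dien-1-yl]alane | C=CC/C=C/[Al](CC(C)C)CC(C)C
F6 | step 3 | lithium butyl(diisobutyl)[(E)-penta-1,4-dien-1-yl]aluminate | [Li+].CCCC[Al-](CC(C)C)(CC(C)C)/C=C/CC=C
F7 | step 3 | (1S,3E)-1-[(2S)-oxiran-2-yl]hepta-3,6-dien-1-ol | C=CC/C=C/C[C@H](O)[C@@H]1CO1
F8 | step 3 | (1S)-1-[(2S)-oxiran-2-yl]-2-[(2R,3R)-3-(prop-2-en-1-yl)oxiran-2-yl]ethan-1-ol | C=CC[C@H]1O[C@@H]1C[C@H](O)[C@@H]2CO2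
F9 | step 3 | (2S,3R,5S)-5-[(2S)-oxiran-2-yl]-2-(prop-2-en-1-yl)oxolan-3-ol | C=CC[C@@H]1O[C@H]([C@@H]2CO2)C[C@H]1O
F10 | step 8 | (2R,4S,5S,7S,8S)-2-[(1S)-1-bromopropyl]-5,7-dichloro-8-(2-oxoethyl)oxocan-4-yl acetate | O=CC[C@@H]1O[C@@H]([C@@H](Br)CC)C[C@H](OC(C)=O)[C@@H](Cl)C[C@@H]1Cl
F11 | step 8 | (2R,4S,5S,7S,8S)-2-[(1S)-1-bromopropyl]-5,7-dichloro-8-[(2E)-5-(trimethylsilyl)pent-2-en-4-yn-1-yl]oxocan-4-yl acetate | C[Si](C)(C)C#C/C=C/C[C@@H]1O[C@@H]([C@@H](Br)CC)C[C@H](OC(C)=O)[C@@H](Cl)C[C@@H]1Cl
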